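**Retrosynthetic overview**

1. Cadinane numbering is used (ring A = C1–C6, ring B = C1, C6–C10; C11–C13 = acrylic acid arm on C7; C14 = methylene on C10; C15 = hydroxymethyl on C4). Late disconnections: the O8 acyl group (esterification with acetonide acid 29), then the C11=C13 and C10=C14 methylenes, leading back to trans-octalone 19.
2. Key disconnection: ring A is cut at C5–C6 and C3–C4. This excises C4=C5 with C15 as a terminal alkyne (propargyl ether 16) and leaves the monocyclic ring B iodoethyl enone 15.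
3. Enabling feature: the ring B enone O=C10–C1=C6 carries the arm C2–C3 on its α-carbon C1. The electrophilic β-carbon C6 and the metallated C3 are the 1,4-related ends of C6–C1–C2–C3, and nickel bridges them with the alkyne in an alkylative formal [4+2] annulation that also fixes C6 and, by protonation, C1.
4. Ring B comes from meso cis-cyclohex-2-ene-1,4-diyl diacetate: enzymatic desymmetrization, Ireland–Claisen rearrangement (C7 arm cis to O8), allylic oxidation, α-iodination/allylation, chain trimming to 15.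
5. Ring order: ring B first (from cyclohexa-1,3-diene), ring A in the key step. The acyl side chain comes from the C4 chiral-pool ester 25.

Key step: step 11

Remark (assumptions): 1, 16, 25 and all reagents are taken as commercial. The hydrolase of step 2 is assumed to give the (1R,4S) monoacetate; this sense is not established here and is the first thing to verify. TBS = tert-butyldimethylsilyl, PMB = 4-methoxybenzyl, Ni(cod)2 = bis(cycloocta-1,5-diene)nickel.

**Route**

Step 1
Reactants: 1 cyclohexa-1,3-diene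
Product: 2 cis-cyclohex-2-ene-1,4-diyl diacetate (meso)
Conditions: Pd(OAc)2 (5 mol %), LiCl (cat.), LiOAc, p-benzoquinone, AcOH, 25 °C
Reagents that add atoms: acetic acid, CC(=O)O
Why: Palladium-catalysed 1,4-diacetoxylation of a 1,3-diene, in which catalytic chloride makes the second acetate attack the π-allyl complex from the face opposite to palladium, so both C–O bonds should end up cis (meso product).

Step 2
Reactants: 2 cis-cyclohex-2-ene-1,4-diyl diacetate
Product: 3 (1R,4S)-4-hydroxycyclohex-2-en-1-yl acetate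
Conditions: lipase (hydrolase screened for this sense, e.g. Candida rugosa lipase), phosphate buffer pH 7, 25 °C, stopped at the monoacetate
Reagents that add atoms: none
Why: Enzymatic desymmetrization of a meso diacetate, in which the hydrolase cleaves one of the two enantiotopic esters and so fixes both carbinol centres (later C1 and C8) in one event; the same enzyme run in the acylation direction on the meso diol would give the antipode if needed.

Step 3
Reactants: 3 (1R,4S)-4-hydroxycyclohex-2-en-1-yl acetate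
Product: 4 (1R,4S)-4-(TBS-oxy)cyclohex-2-en-1-yl acetate
Conditions: TBSCl, imidazole, DMF, 25 °C
Reagents that add atoms: tert-butyldimethylsilyl chloride, CC(C)(C)[Si](C)(C)Cl
Why: Standard silylation of the free secondary alcohol, which protects the future O8 as a poor leaving group β to the later C10 ketone.

Step 4
Reactants: 4 (1R,4S)-4-(TBS-oxy)cyclohex-2-en-1-yl acetate
Product: 7 2-[(1R,6S)-6-(TBS-oxy)cyclohex-2-en-1-yl]acetic acid, via silyl ketene acetal 5 (not isolated), via silyl ester 6 (not isolated)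
Conditions: LDA, TBSCl, DMPU, THF, −78 → 65 °C; then K2CO3, MeOH/H2O; citric acid
Reagents that add atoms: none
Why: Ireland–Claisen rearrangement of the allylic acetate, whose suprafacial [3,3] shift forms the C7–C11 bond on the face that carried the C1–O bond, so the new arm should be cis to the C8 silyloxy group with full chirality transfer and the alkene moves to C1=C6.

Step 5
Reactants: 7 2-[(1R,6S)-6-(TBS-oxy)cyclohex-2-en-1-yl]acetic acid
Product: 8 tert-butyl 2-[(1R,6S)-6-(TBS-oxy)cyclohex-2-en-1-yl]acetate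
Conditions: tert-butyl 2,2,2-trichloroacetimidate, CH2Cl2/cyclohexane, 25 °C
Reagents that add atoms: tert-butyl 2,2,2-trichloroacetimidate, CC(C)(C)OC(=N)C(Cl)(Cl)Cl
Why: Imidate tert-butylation of a carboxylic acid (the acid itself activates the imidate); the tert-butyl ester is chosen because it resists later lactonization onto O8 and survives base and fluoride.

Step 6
Reactants: 8 tert-butyl 2-[(1R,6S)-6-(TBS-oxy)cyclohex-2-en-1-yl]acetate
Product: 9 tert-butyl 2-[(1R,6S)-6-(TBS-oxy)-4-oxocyclohex-2-en-1-yl]acetate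
Conditions: dirhodium tetrakis(caprolactamate) (1 mol %), t-BuOOH, K2CO3, CH2Cl2, 25 °C
Reagents that add atoms: tert-butyl hydroperoxide, CC(C)(C)OO
Why: Allylic C–H oxidation of a cyclohexene to the cyclohexenone, in which the secondary C10–H bonds should be attacked in preference to the hindered tertiary C7–H, placing the carbonyl at C10 and keeping C1=C6.

Step 7
Reactants: 9 tert-butyl 2-[(1R,6S)-6-(TBS-oxy)-4-oxocyclohex-2-en-1-yl]acetate
Product: 10 tert-butyl 2-[(1R,6S)-6-(TBS-oxy)-3-iodo-4-oxocyclohex-2-en-1-yl]acetate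
Conditions: I2, pyridine, CH2Cl2, 0 → 25 °C
Reagents that add atoms: iodine, II
Why: α-Iodination of a cyclic enone (conjugate addition of pyridine, iodination of the enolate, elimination) should give the 2-iodoenone needed for cross-coupling at C1.

Step 8
Reactants: 10 tert-butyl 2-[(1R,6S)-6-(TBS-oxy)-3-iodo-4-oxocyclohex-2-en-1-yl]acetate
Product: 11 tert-butyl 2-[(1R,6S)-6-(TBS-oxy)-4-oxo-3-(prop-2-en-1-yl)cyclohex-2-en-1-yl]acetate
Conditions: allyltributylstannane, PdCl2(PhCN)2 (5 mol %), AsPh3, CuI, NMP, 25 °C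
Reagents that add atoms: allyltributylstannane, C=CC[Sn](CCCC)(CCCC)CCCC
Why: Stille coupling of an α-iodoenone with an allylstannane forms the C1–C2 bond under neutral conditions that the β-silyloxy enone should tolerate.

Step 9
Reactants: 11 tert-butyl 2-[(1R,6S)-6-(TBS-oxy)-4-oxo-3-(prop-2-en-1-yl)cyclohex-2-en-1-yl]acetate
Product: 14 tert-butyl 2-[(1R,6S)-6-(TBS-oxy)-3-(2-hydroxyethyl)-4-oxocyclohex-2-en-1-yl]acetate, via ozonide 12 (not isolated), via aldehyde 13 (not isolated)
Conditions: O3 (1 equiv), CH2Cl2, −78 °C; PPh3, −78 → 0 °C; then NaBH(OAc)3, AcOH, 0 °C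
Reagents that add atoms: ozone, [O-][O+]=O
Why: Ozonolysis should cleave the electron-richer terminal alkene in preference to the enone C=C, and the labile β,γ-unsaturated aldehyde is reduced in the same flask by NaBH(OAc)3, which reduces aldehydes but not ketones or enones.

Step 10
Reactants: 14 tert-butyl 2-[(1R,6S)-6-(TBS-oxy)-3-(2-hydroxyethyl)-4-oxocyclohex-2-en-1-yl]acetate
Product: 15 tert-butyl 2-[(1R,6S)-6-(TBS-oxy)-3-(2-iodoethyl)-4-oxocyclohex-2-en-1-yl]acetate
Conditions: I2, PPh3, imidazole, CH2Cl2, 0 °C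
Reagents that add atoms: iodine, II
Why: Appel-type iodination of the primary alcohol under neutral conditions should give the primary iodide that is the zinc precursor (C3).

Step 11
Reactants: 15 tert-butyl 2-[(1R,6S)-6-(TBS-oxy)-3-(2-iodoethyl)-4-oxocyclohex-2-en-1-yl]acetate, 16 1-methoxy-4-[(prop-2-yn-1-yloxy)methyl]benzene
Product: 19 tert-butyl (1S,6R,7R,8S)-8-(TBS-oxy)-15-(PMB-oxy)-10-oxo-13,14-dinorcadin-4-en-12-oate (trans-fused octalone), via alkylzinc iodide 17 (not isolated), via zinc enolate 18 (not isolated)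
Conditions: activated Zn dust, LiCl, THF, 30 °C; then slow addition to Ni(cod)2 (10 mol %, no phosphine) and 16 (3 equiv), THF, high dilution, 0 → 25 °C; aq NH4Cl; then DBU (cat.), CH2Cl2, 0 °C
Reagents that add atoms: none
Why: Proposed new method: zinc inserts into the primary C3–I bond; zerovalent nickel then joins the zinc-activated enone and the terminal alkyne by oxidative cyclization (C6–C5 bond, alkenylnickel at C4, zinc enolate at O10), the tethered C3–Zn group transmetalates to nickel, and C(sp2)–C(sp3) reductive elimination forms C3–C4 and returns zerovalent nickel. The closest known reactions are the nickel-catalysed three-component alkylative coupling of enones, terminal alkynes and organozinc reagents and the nickel-catalysed alkylative cyclization of alkynyl enones with organozincs; new here is that the organozinc, not the alkyne, is tethered to the enone through its α-carbon, which turns the coupling into a formal [4+2] annulation. Ring A (C1–C6) is the only ring closed: its first bond (C6–C5) is made intermolecularly and the ring-closing bond (C3–C4) by reductive elimination from a seven-membered nickelacycle, the syn addition across the alkyne giving the ring (Z) alkene. C6 is set by binding of nickel and delivery of the alkyne to the enone face opposite to the C7 acetate arm and the C8 silyloxy group, which sit cis on the other face; C1 is set afterwards by protonation of the enolate and base equilibration to the trans-fused decalone, in which the C1–C2 and C6–C5 bonds are both equatorial. The step needs the enone β-carbon to bond to the unsubstituted alkyne carbon and the alkyl group to the substituted one (the tether cannot enforce this), which the steric difference between H and CH2OPMB and the branched, hindered C6 should secure, as terminal alkynes behave in the intermolecular precedent. It also needs alkyl transfer to outrun β-hydride elimination from C3–Ni, direct conjugate addition and alkyne oligomerization, for which the phosphine-free catalyst, high dilution and slow addition of the zinc reagent to excess alkyne are chosen.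

Step 12
Reactants: 19 octalone
Product: 20 tert-butyl (1S,6S,7R,8S)-8-(TBS-oxy)-15-(PMB-oxy)-13-norcadina-4,10(14)-dien-12-oate
Conditions: Zn, CH2Br2, TiCl4 (pre-formed reagent, THF), CH2Cl2, 0 → 25 °C
Reagents that add atoms: dibromomethane, BrCBr
Why: Takai–Lombardo methylenation with the zinc/titanium gem-dimetallic reagent should convert the ketone to the exocyclic C10=C14 alkene without base, so the epimerizable C1 centre, the β-silyloxy group and the ester are not endangered.

Step 13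
Reactants: 20 tert-butyl (1S,6S,7R,8S)-8-(TBS-oxy)-15-(PMB-oxy)-13-norcadina-4,10(14)-dien-12-oate
Product: 23 tert-butyl (1S,6S,7S,8S)-8-(TBS-oxy)-15-(PMB-oxy)cadina-4,10(14),11(13)-trien-12-oate, via Mannich base 21 (not isolated), via ammonium iodide 22 (not isolated)
Conditions: LDA, THF, −78 °C; Me2N=CH2+ I−, −78 → 0 °C; then MeI, THF/MeOH, 25 °C; then DBU, CH2Cl2, 25 °C
Reagents that add atoms: N,N-dimethylmethyleneiminium iodide (Eschenmoser's salt), C=[N+](C)C.[I-]
Why: Mannich reaction of the lithium ester enolate with Eschenmoser's salt, then exhaustive methylation and base-induced elimination of trimethylamine, is the standard α-methylenation of esters and should create the C11=C13 acrylate.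

Step 14
Reactants: 23 tert-butyl (1S,6S,7S,8S)-8-(TBS-oxy)-15-(PMB-oxy)cadina-4,10(14),11(13)-trien-12-oate
Product: 24 tert-butyl (1S,6S,7S,8S)-8-hydroxy-15-(PMB-oxy)cadina-4,10(14),11(13)-trien-12-oate
Conditions: HF·pyridine, pyridine, THF, 0 → 25 °C
Reagents that add atoms: none
Why: Buffered fluoride desilylation removes the secondary silyl ether without touching the PMB ether, and the hindered tert-butyl ester should not lactonize onto the free C8 hydroxyl under these non-basic conditions.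

Step 15
Reactants: 25 methyl 2-[(4S)-2,2-dimethyl-1,3-dioxolan-4-yl]acetate
Product: 28 methyl 2-[(4S)-2,2-dimethyl-1,3-dioxolan-4-yl]prop-2-enoate, via Mannich base 26 (not isolated), via ammonium iodide 27 (not isolated)
Conditions: LDA, THF, −78 °C; Me2N=CH2+ I−, −78 → −20 °C; then MeI, THF/MeOH, 25 °C; then DBU, CH2Cl2, 0 °C
Reagents that add atoms: N,N-dimethylmethyleneiminium iodide (Eschenmoser's salt), C=[N+](C)C.[I-]
Why: The same Mannich/methylation/elimination α-methylenation, run on the lithium enolate of this β-alkoxy ester at −78 °C so that β-elimination of the acetonide oxygen does not compete; the stereocentre is not involved.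

Step 16
Reactants: 28 methyl 2-[(4S)-2,2-dimethyl-1,3-dioxolan-4-yl]prop-2-enoate
Product: 29 2-[(4S)-2,2-dimethyl-1,3-dioxolan-4-yl]prop-2-enoic acid
Conditions: LiOH, THF/H2O, 0 °C; cold dilute HCl to pH 3–4
Reagents that add atoms: lithium hydroxide, [Li+].[OH-]
Why: Saponification of the methyl ester, with careful cold acidification so that the acetonide should survive.

Step 17
Reactants: 24 tert-butyl (1S,6S,7S,8S)-8-hydroxy-15-(PMB-oxy)cadina-4,10(14),11(13)-trien-12-oate, 29 2-[(4S)-2,2-dimethyl-1,3-dioxolan-4-yl]prop-2-enoic acid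
Product: 31 tert-butyl (1S,6S,7S,8S)-8-({2-[(4S)-2,2-dimethyl-1,3-dioxolan-4-yl]prop-2-enoyl}oxy)-15-(PMB-oxy)cadina-4,10(14),11(13)-trien-12-oate, via mixed anhydride 30 (not isolated)
Conditions: 29, 2,4,6-trichlorobenzoyl chloride, Et3N, THF, 0 → 25 °C; then 24, DMAP, toluene, 25 °C
Reagents that add atoms: none
Why: Yamaguchi esterification through the mixed anhydride acylates hindered secondary alcohols, and the C8 configuration is retained because the C8–O bond is not broken.

Step 18
Reactants: 31 fully protected ester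
Product: 32 (1S,6S,7S,8S)-8-{[(3S)-3,4-dihydroxy-2-methylidenebutanoyl]oxy}-15-hydroxycadina-4,10(14),11(13)-trien-12-oic acid (target)
Conditions: TFA/CH2Cl2 (1:4), anisole, H2O (5 equiv), 0 → 20 °C
Reagents that add atoms: none
Why: Acidolysis should remove the three acid-labile groups in one operation (tert-butyl ester as isobutene, PMB ether by benzyl transfer to anisole, acetonide by hydrolysis) and avoids base, which would cyclize the dihydroxy acyl group onto its own ester.

**Compound list**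

1 | cyclohexa-1,3-diene | C1=CC=CCC1 | starting material
2 | cis-cyclohex-2-ene-1,4-diyl diacetate (meso) | C1=C[C@H](OC(C)=O)CC[C@@H]1OC(C)=O | intermediate
3 | (1R,4S)-4-hydroxycyclohex-2-en-1-yl acetate | C1=C[C@H](OC(C)=O)CC[C@@H]1O | intermediate
4 | (1R,4S)-4-(TBS-oxy)cyclohex-2-en-1-yl acetate | C1=C[C@H](OC(C)=O)CC[C@@H]1O[Si](C)(C)C(C)(C)C | intermediate
5 | 1-(TBS-oxy)ethenyl (1R,4S)-4-(TBS-oxy)cyclohex-2-en-1-yl ether (silyl ketene acetal) | C1=C[C@H](OC(=C)O[Si](C)(C)C(C)(C)C)CC[C@@H]1O[Si](C)(C)C(C)(C)C | intermediate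
6 | TBS 2-[(1R,6S)-6-(TBS-oxy)cyclohex-2-en-1-yl]acetate (silyl ester) | CC(C)(C)[Si](C)(C)OC(=O)C[C@@H]1C=CCC[C@@H]1O[Si](C)(C)C(C)(C)C | intermediate
7 | 2-[(1R,6S)-6-(TBS-oxy)cyclohex-2-en-1-yl]acetic acid (arm and silyloxy cis) | OC(=O)C[C@@H]1C=CCC[C@@H]1O[Si](C)(C)C(C)(C)C | intermediate
8 | tert-butyl 2-[(1R,6S)-6-(TBS-oxy)cyclohex-2-en-1-yl]acetate | CC(C)(C)OC(=O)C[C@@H]1C=CCC[C@@H]1O[Si](C)(C)C(C)(C)C | intermediate
9 | tert-butyl 2-[(1R,6S)-6-(TBS-oxy)-4-oxocyclohex-2-en-1-yl]acetate | CC(C)(C)OC(=O)C[C@@H]1C=CC(=O)C[C@@H]1O[Si](C)(C)C(C)(C)C | intermediate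
10 | tert-butyl 2-[(1R,6S)-6-(TBS-oxy)-3-iodo-4-oxocyclohex-2-en-1-yl]acetate | CC(C)(C)OC(=O)C[C@@H]1C=C(I)C(=O)C[C@@H]1O[Si](C)(C)C(C)(C)C | intermediate
11 | tert-butyl 2-[(1R,6S)-6-(TBS-oxy)-4-oxo-3-(prop-2-en-1-yl)cyclohex-2-en-1-yl]acetate | CC(C)(C)OC(=O)C[C@@H]1C=C(CC=C)C(=O)C[C@@H]1O[Si](C)(C)C(C)(C)C | intermediate
12 | tert-butyl 2-[(1R,6S)-6-(TBS-oxy)-4-oxo-3-(1,2,4-trioxolan-3-ylmethyl)cyclohex-2-en-1-yl]acetate (ozonide) | CC(C)(C)OC(=O)C[C@@H]1C=C(CC2OCOO2)C(=O)C[C@@H]1O[Si](C)(C)C(C)(C)C | intermediate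
13 | tert-butyl 2-[(1R,6S)-6-(TBS-oxy)-4-oxo-3-(2-oxoethyl)cyclohex-2-en-1-yl]acetate (aldehyde) | CC(C)(C)OC(=O)C[C@@H]1C=C(CC=O)C(=O)C[C@@H]1O[Si](C)(C)C(C)(C)C | intermediate
14 | tert-butyl 2-[(1R,6S)-6-(TBS-oxy)-3-(2-hydroxyethyl)-4-oxocyclohex-2-en-1-yl]acetate | CC(C)(C)OC(=O)C[C@@H]1C=C(CCO)C(=O)C[C@@H]1O[Si](C)(C)C(C)(C)C | intermediate
15 | tert-butyl 2-[(1R,6S)-6-(TBS-oxy)-3-(2-iodoethyl)-4-oxocyclohex-2-en-1-yl]acetate | CC(C)(C)OC(=O)C[C@@H]1C=C(CCI)C(=O)C[C@@H]1O[Si](C)(C)C(C)(C)C | intermediate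
16 | 1-methoxy-4-[(prop-2-yn-1-yloxy)methyl]benzene (PMB propargyl ether) | C#CCOCc1ccc(OC)cc1 | starting material
17 | alkylzinc iodide of 15 (C3–ZnI) | CC(C)(C)OC(=O)C[C@@H]1C=C(CC[Zn]I)C(=O)C[C@@H]1O[Si](C)(C)C(C)(C)C | intermediate
18 | iodozinc enolate of 19 (C10–O–ZnI, C1=C10) | CC(C)(C)OC(=O)C[C@@H]1[C@H]2C=C(COCc3ccc(OC)cc3)CCC2=C(O[Zn]I)C[C@@H]1O[Si](C)(C)C(C)(C)C | intermediate
19 | tert-butyl (1S,6R,7R,8S)-8-(TBS-oxy)-15-(PMB-oxy)-10-oxo-13,14-dinorcadin-4-en-12-oate (trans ring fusion; C7 arm cis to O8 and trans to C5) | CC(C)(C)OC(=O)C[C@@H]1[C@H]2C=C(COCc3ccc(OC)cc3)CC[C@@H]2C(=O)C[C@@H]1O[Si](C)(C)C(C)(C)C | intermediate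
20 | tert-butyl (1S,6S,7R,8S)-8-(TBS-oxy)-15-(PMB-oxy)-13-norcadina-4,10(14)-dien-12-oate | CC(C)(C)OC(=O)C[C@@H]1[C@H]2C=C(COCc3ccc(OC)cc3)CC[C@@H]2C(=C)C[C@@H]1O[Si](C)(C)C(C)(C)C | intermediate
21 | tert-butyl 13-(dimethylamino)-8-(TBS-oxy)-15-(PMB-oxy)cadina-4,10(14)-dien-12-oate (C11 epimers; ring centres as in 20) | CC(C)(C)OC(=O)C(CN(C)C)[C@@H]1[C@H]2C=C(COCc3ccc(OC)cc3)CC[C@@H]2C(=C)C[C@@H]1O[Si](C)(C)C(C)(C)C | intermediate
22 | trimethylammonium iodide of 21 | CC(C)(C)OC(=O)C(C[N+](C)(C)C)[C@@H]1[C@H]2C=C(COCc3ccc(OC)cc3)CC[C@@H]2C(=C)C[C@@H]1O[Si](C)(C)C(C)(C)C.[I-] | intermediate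
23 | tert-butyl (1S,6S,7S,8S)-8-(TBS-oxy)-15-(PMB-oxy)cadina-4,10(14),11(13)-trien-12-oate | C=C(C(=O)OC(C)(C)C)[C@@H]1[C@H]2C=C(COCc3ccc(OC)cc3)CC[C@@H]2C(=C)C[C@@H]1O[Si](C)(C)C(C)(C)C | intermediate
24 | tert-butyl (1S,6S,7S,8S)-8-hydroxy-15-(PMB-oxy)cadina-4,10(14),11(13)-trien-12-oate | C=C(C(=O)OC(C)(C)C)[C@@H]1[C@H]2C=C(COCc3ccc(OC)cc3)CC[C@@H]2C(=C)C[C@@H]1O | intermediate
25 | methyl 2-[(4S)-2,2-dimethyl-1,3-dioxolan-4-yl]acetate | COC(=O)C[C@H]1COC(C)(C)O1 | starting material
26 | methyl 3-(dimethylamino)-2-[(4S)-2,2-dimethyl-1,3-dioxolan-4-yl]propanoate (C2 epimers) | COC(=O)C(CN(C)C)[C@H]1COC(C)(C)O1 | intermediate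
27 | trimethylammonium iodide of 26 | COC(=O)C(C[N+](C)(C)C)[C@H]1COC(C)(C)O1.[I-] | intermediate
28 | methyl 2-[(4S)-2,2-dimethyl-1,3-dioxolan-4-yl]prop-2-enoate | COC(=O)C(=C)[C@H]1COC(C)(C)O1 | intermediate
29 | 2-[(4S)-2,2-dimethyl-1,3-dioxolan-4-yl]prop-2-enoic acid | OC(=O)C(=C)[C@H]1COC(C)(C)O1 | intermediate
30 | 2-[(4S)-2,2-dimethyl-1,3-dioxolan-4-yl]prop-2-enoic 2,4,6-trichlorobenzoic anhydride | C=C(C(=O)OC(=O)c1c(Cl)cc(Cl)cc1Cl)[C@H]2COC(C)(C)O2 | intermediate
31 | tert-butyl (1S,6S,7S,8S)-8-({2-[(4S)-2,2-dimethyl-1,3-dioxolan-4-yl]prop-2-enoyl}oxy)-15-(PMB-oxy)cadina-4,10(14),11(13)-trien-12-oate | C=C(C(=O)OC(C)(C)C)[C@@H]1[C@H]2C=C(COCc3ccc(OC)cc3)CC[C@@H]2C(=C)C[C@@H]1OC(=O)C(=C)[C@H]4COC(C)(C)O4 | intermediate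
32 | (1S,6S,7S,8S)-8-{[(3S)-3,4-dihydroxy-2-methylidenebutanoyl]oxy}-15-hydroxycadina-4,10(14),11(13)-trien-12-oic acid | C=C(C(=O)O)[C@@H]1[C@H]2C=C(CO)CC[C@@H]2C(=C)C[C@@H]1OC(=O)C(=C)[C@H](O)CO | target

**Totals**

Total step count: 18.
Longest linear sequence: 16 steps (steps 1–14, 17, 18, from 1).

**Steps most likely to fail**

Step 11 (key step, proposed new method). What may go wrong:
- β-hydride elimination or protonation at the alkenylnickel stage, giving open-chain reductive coupling instead of ring closure;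
- insertion of the alkyne with the opposite regiochemistry;
- nickel-mediated oligomerization of the terminal alkyne or direct conjugate addition of the zinc reagent;
- elimination of the silyloxy group during the C1 equilibration.

Fallback with known chemistry, setting out from 15 and coming back at 19. The alkylzinc iodide 17 is made as before and joined by Negishi coupling (Pd2(dba)3, SPhos, THF) with 2-bromoallyl 4-methoxybenzyl ether (C=C(Br)COCc1ccc(OC)cc1), which forms C3–C4 and should give tert-butyl 2-[(1R,6S)-6-(TBS-oxy)-3-{3-[(PMB-oxy)methyl]but-3-en-1-yl}-4-oxocyclohex-2-en-1-yl]acetate F1. Copper-catalysed conjugate addition of vinylmagnesium bromide (CuBr·SMe2, THF, −78 °C), anti to the C7 arm, then protonation and base equilibration, should give the 2-ethenyl ketone tert-butyl 2-[6-(TBS-oxy)-2-ethenyl-3-{3-[(PMB-oxy)methyl]but-3-en-1-yl}-4-oxocyclohexyl]acetate F2 (ring centres as in 19). Ring-closing metathesis with the second-generation Grubbs catalyst (CH2Cl2, 40 °C) then closes ring A by forming C4=C5 and returns to 19.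

Step 18 (global acidolysis). What may go wrong: migration of the exocyclic C10=C14 alkene into the ring, ionization at the allylic C15–O bond, and acid-catalysed cyclization of the freed diol onto its own ester, all driven by the acid strength that the tert-butyl ester demands.

Fallback that removes the tert-butyl ester from the endgame, setting out from 23 and coming back at 32. DIBAL-H (CH2Cl2, −78 °C) reduces the ester to 8-(TBS-oxy)-15-(PMB-oxy)cadina-4,10(14),11(13)-trien-12-ol F3. TBAF (THF) gives 15-(PMB-oxy)cadina-4,10(14),11(13)-triene-8,12-diol F4, which cannot lactonize. Selective silylation of the primary allylic hydroxyl (TESCl, imidazole, CH2Cl2, −78 °C) gives 12-(triethylsilyloxy)-15-(PMB-oxy)cadina-4,10(14),11(13)-trien-8-ol F5. Acylation with mixed anhydride 30 (DMAP, toluene) gives the 8-O-{2-[(4S)-2,2-dimethyl-1,3-dioxolan-4-yl]prop-2-enoyl} ester of F5, F6. Buffered HF·pyridine frees the corresponding 12-ol F7. MnO2 (CH2Cl2) gives the 12-al F8, and Pinnick oxidation (NaClO2, NaH2PO4, 2-methylbut-2-ene, t-BuOH/H2O) gives 8-({2-[(4S)-2,2-dimethyl-1,3-dioxolan-4-yl]prop-2-enoyl}oxy)-15-(PMB-oxy)cadina-4,10(14),11(13)-trien-12-oic acid F9. Only the PMB ether and the acetonide then remain, and dilute TFA (5 % in wet CH2Cl2, anisole, 0 °C) should release 32.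

Step 6 (allylic oxidation). What may go wrong: hydrogen abstraction at the tertiary allylic C7–H or allylic transposition of the intermediate radical, leading to the regioisomeric enone, and over-oxidation.

Fallback by an ene/[2,3]-sigmatropic hydroxylation instead of radical peroxidation, setting out from 8 and coming back at 9. SeO2 (cat.) with t-BuOOH (CH2Cl2, 25 °C) should hydroxylate the allylic CH2 without moving the alkene, giving tert-butyl 2-[(1R,6S)-6-(TBS-oxy)-4-hydroxycyclohex-2-en-1-yl]acetate F10 (C4 epimers). Dess–Martin periodinane (CH2Cl2) then oxidizes it to 9.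

**Further compounds**

F1 | step 11 | tert-butyl 2-[(1R,6S)-6-(TBS-oxy)-3-{3-[(PMB-oxy)methyl]but-3-en-1-yl}-4-oxocyclohex-2-en-1-yl]acetate | CC(C)(C)OC(=O)C[C@@H]1C=C(CCC(=C)COCc2ccc(OC)cc2)C(=O)C[C@@H]1O[Si](C)(C)C(C)(C)C
F2 | step 11 | tert-butyl 2-[6-(TBS-oxy)-2-ethenyl-3-{3-[(PMB-oxy)methyl]but-3-en-1-yl}-4-oxocyclohexyl]acetate (ring centres as in 19) | CC(C)(C)OC(=O)C[C@@H]1[C@@H](C=C)[C@H](CCC(=C)COCc2ccc(OC)cc2)C(=O)C[C@@H]1O[Si](C)(C)C(C)(C)C
F3 | step 18 | 8-(TBS-oxy)-15-(PMB-oxy)cadina-4,10(14),11(13)-trien-12-ol | C=C(CO)[C@@H]1[C@H]2C=C(COCc3ccc(OC)cc3)CC[C@@H]2C(=C)C[C@@H]1O[Si](C)(C)C(C)(C)C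
F4 | step 18 | 15-(PMB-oxy)cadina-4,10(14),11(13)-triene-8,12-diol | C=C(CO)[C@@H]1[C@H]2C=C(COCc3ccc(OC)cc3)CC[C@@H]2C(=C)C[C@@H]1O
F5 | step 18 | 12-(triethylsilyloxy)-15-(PMB-oxy)cadina-4,10(14),11(13)-trien-8-ol | C=C(CO[Si](CC)(CC)CC)[C@@H]1[C@H]2C=C(COCc3ccc(OC)cc3)CC[C@@H]2C(=C)C[C@@H]1O
F6 | step 18 | 12-(triethylsilyloxy)-15-(PMB-oxy)cadina-4,10(14),11(13)-trien-8-yl 2-[(4S)-2,2-dimethyl-1,3-dioxolan-4-yl]prop-2-enoate | C=C(CO[Si](CC)(CC)CC)[C@@H]1[C@H]2C=C(COCc3ccc(OC)cc3)CC[C@@H]2C(=C)C[C@@H]1OC(=O)C(=C)[C@H]4COC(C)(C)O4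
F7 | step 18 | 12-hydroxy-15-(PMB-oxy)cadina-4,10(14),11(13)-trien-8-yl 2-[(4S)-2,2-dimethyl-1,3-dioxolan-4-yl]prop-2-enoate | C=C(CO)[C@@H]1[C@H]2C=C(COCc3ccc(OC)cc3)CC[C@@H]2C(=C)C[C@@H]1OC(=O)C(=C)[C@H]4COC(C)(C)O4
F8 | step 18 | 12-oxo-15-(PMB-oxy)cadina-4,10(14),11(13)-trien-8-yl 2-[(4S)-2,2-dimethyl-1,3-dioxolan-4-yl]prop-2-enoate | C=C(C=O)[C@@H]1[C@H]2C=C(COCc3ccc(OC)cc3)CC[C@@H]2C(=C)C[C@@H]1OC(=O)C(=C)[C@H]4COC(C)(C)O4
F9 | step 18 | 8-({2-[(4S)-2,2-dimethyl-1,3-dioxolan-4-yl]prop-2-enoyl}oxy)-15-(PMB-oxy)cadina-4,10(14),11(13)-trien-12-oic acid | C=C(C(=O)O)[C@@H]1[C@H]2C=C(COCc3ccc(OC)cc3)CC[C@@H]2C(=C)C[C@@H]1OC(=O)C(=C)[C@H]4COC(C)(C)O4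
F10 | step 6 | tert-butyl 2-[(1R,6S)-6-(TBS-oxy)-4-hydroxycyclohex-2-en-1-yl]acetate (C4 epimers) | CC(C)(C)OC(=O)C[C@@H]1C=CC(O)C[C@@H]1O[Si](C)(C)C(C)(C)C
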